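## Retrosynthetic overview

1. The target comes from saponification of an angular tricyclic δ-lactone. The lactone masks the C5 phenol and the acid at once. The C8 prenyl group goes onto the only aromatic C–H still free.
2. The chroman CH2 comes from ionic deoxygenation of a trans-2,3-dimethylchroman-4-one. That ketone comes from an o-hydroxyaryl tigloyl ketone by an alkaloid-catalysed oxa-Michael closure, which sets C2. Equilibration sets C3.
3. The tigloyl ketone comes from (R)-5,7-dimethoxy-4-propylchroman-2-one and tigloyl chloride, by Friedel–Crafts acylation with chelation-controlled loss of one methyl.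
4. Key disconnection: that lactone comes from C2v-symmetric 3,5-dimethoxyphenol and (E)-hex-2-enal. One enantioselective carbene-catalysed oxidative annulation joins them through a dearomatised cyclohexadienone. It sets the benzylic centre and makes every ring position different.
5. Ring order: arene (bought), then the δ-lactone ring, then the dihydropyranone/chroman ring.

Assumption: the sense of induction of the triazolium catalyst (step 1) and of quinidine (step 3) is assigned by analogy; the enantiomeric triazolium salt and quinine are equally available and would be swapped in if a first run shows the opposite sense.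

## Route

Step 1
Reactants: 1 3,5-dimethoxyphenol; 2 (E)-hex-2-enal
Product: 5 (4R)-5,7-dimethoxy-4-propylchroman-2-one, via hexenoyl azolium 3 (not isolated), via cyclohexadienone 4 (not isolated)
Conditions: (5aS,10bR)-N-mesityl aminoindanol-derived triazolium chloride (10 mol %), DBU (20 mol %), 3,3',5,5'-tetra-tert-butyldiphenoquinone (DQ, 1.2 equiv), 4 Å MS, toluene, 40 °C
Reagents that add atoms: none
Why: Proposed new method: DQ oxidises the Breslow intermediate of 2 to the α,β-unsaturated acyl azolium 3, the phenol of symmetric 1 binds at the acyl carbon and delivers one of its two equivalent ortho carbons to the β-carbon (Coates–Claisen [3,3] or ion-paired Michael addition) on the face left open by the indane wall, giving the dearomatised dienone 4 with the new centre already R, tautomerisation restores the arene and the single OH closes the lactone and releases the carbene, while competing O-acylation is reversible under carbene catalysis and C–C bond formation is the irreversible sink; the closest known reaction type is the NHC-catalysed oxidative [3+3] annulation of enals or ynals with 2-naphthols, kojic acids and 1,3-dicarbonyls.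

Step 2
Reactants: 5 (4R)-5,7-dimethoxy-4-propylchroman-2-one; 6 tigloyl chloride ((E)-2-methylbut-2-enoyl chloride)
Product: 8 (4R)-7-hydroxy-5-methoxy-8-[(E)-2-methylbut-2-enoyl]-4-propylchroman-2-one, via dimethoxy tigloyl ketone 7 (not isolated)
Conditions: AlCl3 (3.5 equiv), CH2Cl2, 0 °C to rt; ice/1 M HCl
Reagents that add atoms: none
Why: Friedel–Crafts acylation goes to C8, which is para to the 5-OMe and less hindered than C6 between two methoxy groups (Nazarov closure is blocked because both ortho positions of the new ketone carry oxygen), and AlCl3 chelated to that ketone then cleaves only the ortho 7-OMe, the aluminium phenoxide chelate being too poor a nucleophile to cyclise early and the C4 centre being safe because its loss would need an unstabilised secondary cation.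

Step 3
Reactants: 8 (4R)-7-hydroxy-5-methoxy-8-[(E)-2-methylbut-2-enoyl]-4-propylchroman-2-one
Product: 10 (4R,8S,9S)-5-methoxy-8,9-dimethyl-4-propyl-3,4,8,9-tetrahydro-2H,10H-pyrano[2,3-f]chromene-2,10-dione (trans-dimethyl), via cis-chromanone 9 (not isolated)
Conditions: quinidine (20 mol %), PhCl, 15 °C; then Et3N (2 equiv), 45 °C; chromatography
Reagents that add atoms: none
Why: Cinchona-alkaloid-catalysed intramolecular oxa-Michael addition, in which the quinuclidine N deprotonates the chelated phenol while the C9-OH binds the enone so that the phenoxide attacks one face of the tigloyl β-carbon and sets C8 as S (pseudo-enantiomeric to the quinine-catalysed closure of 7-hydroxy-8-tigloylcoumarins), kinetic protonation anti to the new methyl gives cis 9, and Et3N then epimerises only the α-centre C9 through the enolate, whose reprotonation is much faster than β-elimination of aryloxide, to the thermodynamically preferred trans 10 (roughly 4:1, residual cis removed).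

Step 4
Reactants: 10 (4R,8S,9S)-5-methoxy-8,9-dimethyl-4-propyl-3,4,8,9-tetrahydro-2H,10H-pyrano[2,3-f]chromene-2,10-dione
Product: 12 (4R,8S,9R)-5-methoxy-8,9-dimethyl-4-propyl-3,4,9,10-tetrahydro-2H,8H-pyrano[2,3-f]chromen-2-one, via benzylic carbinol 11 (not isolated)
Conditions: Et3SiH (8 equiv), TFA/CH2Cl2 1:1, 0 °C to rt
Reagents that add atoms: none
Why: Ionic hydrogenation (Kursanov–Parnes type), in which the protonated donor-rich aryl ketone takes hydride to give carbinol 11, this ionises at once to a benzylic cation stabilised by three oxygen donors and is reduced again to CH2, the lactone and ethers are inert, no alkene is present yet, and a large excess of silane at low temperature keeps hydride capture faster than ketone enolisation or loss of H-9 from the cation, so C9 keeps its geometry (its descriptor changes from S to R only through CIP priorities).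

Step 5
Reactants: 12 (4R,8S,9R)-5-methoxy-8,9-dimethyl-4-propyl-3,4,9,10-tetrahydro-2H,8H-pyrano[2,3-f]chromen-2-one; 13 2-methylbut-3-en-2-ol
Product: 14 (4R,8S,9R)-5-methoxy-8,9-dimethyl-6-(3-methylbut-2-en-1-yl)-4-propyl-3,4,9,10-tetrahydro-2H,8H-pyrano[2,3-f]chromen-2-one
Conditions: BF3·OEt2 (0.5 equiv), 13 (1.5 equiv, slow addition), CH2Cl2, −20 to 0 °C
Reagents that add atoms: none
Why: Friedel–Crafts prenylation, in which BF3 ionises the tertiary allylic alcohol and the arene attacks the unhindered primary allyl terminus through C6, the only aromatic C–H left and one flanked by two alkoxy donors as in 1,3,5-trimethoxybenzene, while the absence of a free phenol next to the new prenyl group prevents closure to a dimethylchroman and no stereocentre is touched.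

Step 6
Reactants: 14 (4R,8S,9R)-5-methoxy-8,9-dimethyl-6-(3-methylbut-2-en-1-yl)-4-propyl-3,4,9,10-tetrahydro-2H,8H-pyrano[2,3-f]chromen-2-one
Product: 16 (3R)-3-[(2S,3R)-5-hydroxy-7-methoxy-2,3-dimethyl-8-(3-methylbut-2-en-1-yl)chroman-6-yl]hexanoic acid (CNP0275989.1), via dilithium salt 15 (not isolated)
Conditions: LiOH·H2O (3 equiv), THF/H2O 3:1, 0 °C to rt, Ar; then cold 0.5 M HCl to pH 4–5, EtOAc, no heating
Reagents that add atoms: lithium hydroxide, [Li+].[OH-]
Why: Saponification of the activated aryl ester opens the δ-lactone to carboxylate/phenoxide 15, none of the three stereocentres is α to a carbonyl so none can epimerise, and cold acidification only to pH 4–5 avoids relactonisation.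

## Compound list

1 | 3,5-dimethoxyphenol | COc1cc(O)cc(OC)c1 | starting material
2 | (E)-hex-2-enal | CCC/C=C/C=O | starting material
3 | (E)-hex-2-enoyl azolium, acyl group on the carbene carbon of the (5aS,10bR)-N-mesityl indeno-triazolo-oxazinium catalyst (chloride) | CCC/C=C/C(=O)c1n2[C@@H]3c4ccccc4C[C@@H]3OCc2n[n+]1-c1c(C)cc(C)cc1C.[Cl-] | intermediate
4 | catalyst-bound 3,5-dimethoxycyclohexa-2,4-dien-1-one, C6 bonded to the new (R) carbon, side chain as azolium enolate (ring sp3 centre undefined) | CCC[C@H](C=C([O-])c1n2[C@@H]3c4ccccc4C[C@@H]3OCc2n[n+]1-c1c(C)cc(C)cc1C)C1C(=O)C=C(OC)C=C1OC | intermediate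
5 | (4R)-5,7-dimethoxy-4-propylchroman-2-one | CCC[C@H](CC(=O)O1)c2c1cc(OC)cc2OC | intermediate
6 | tigloyl chloride, (E)-2-methylbut-2-enoyl chloride | C/C=C(\C)C(=O)Cl | starting material
7 | (4R)-5,7-dimethoxy-8-[(E)-2-methylbut-2-enoyl]-4-propylchroman-2-one | CCC[C@H](CC(=O)O1)c2c1c(C(=O)/C(C)=C/C)c(OC)cc2OC | intermediate
8 | (4R)-7-hydroxy-5-methoxy-8-[(E)-2-methylbut-2-enoyl]-4-propylchroman-2-one | CCC[C@H](CC(=O)O1)c2c1c(C(=O)/C(C)=C/C)c(O)cc2OC | intermediate
9 | (4R,8S,9R)-5-methoxy-8,9-dimethyl-4-propyl-3,4,8,9-tetrahydro-2H,10H-pyrano[2,3-f]chromene-2,10-dione (cis-dimethyl) | CCC[C@H](CC(=O)O1)c2c1c3c(cc2OC)O[C@@H](C)[C@@H](C)C3=O | intermediate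
10 | (4R,8S,9S)-5-methoxy-8,9-dimethyl-4-propyl-3,4,8,9-tetrahydro-2H,10H-pyrano[2,3-f]chromene-2,10-dione (trans-dimethyl) | CCC[C@H](CC(=O)O1)c2c1c3c(cc2OC)O[C@@H](C)[C@H](C)C3=O | intermediate
11 | 10-hydroxy compound from 10 (C4, C8 and C9 geometry as in 10, C10 epimers) | CCC[C@H](CC(=O)O1)c2c1c3c(cc2OC)O[C@@H](C)[C@H](C)C3O | intermediate
12 | (4R,8S,9R)-5-methoxy-8,9-dimethyl-4-propyl-3,4,9,10-tetrahydro-2H,8H-pyrano[2,3-f]chromen-2-one | CCC[C@H](CC(=O)O1)c2c1c3c(cc2OC)O[C@@H](C)[C@H](C)C3 | intermediate
13 | 2-methylbut-3-en-2-ol | CC(C)(O)C=C | starting material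
14 | (4R,8S,9R)-5-methoxy-8,9-dimethyl-6-(3-methylbut-2-en-1-yl)-4-propyl-3,4,9,10-tetrahydro-2H,8H-pyrano[2,3-f]chromen-2-one | CCC[C@H](CC(=O)O1)c2c1c3c(c(CC=C(C)C)c2OC)O[C@@H](C)[C@H](C)C3 | intermediate
15 | dilithium carboxylate/phenoxide of 16 | CCC[C@H](CC(=O)[O-])c1c([O-])c2c(c(CC=C(C)C)c1OC)O[C@@H](C)[C@H](C)C2.[Li+].[Li+] | intermediate
16 | (3R)-3-[(2S,3R)-5-hydroxy-7-methoxy-2,3-dimethyl-8-(3-methylbut-2-en-1-yl)chroman-6-yl]hexanoic acid | CCC[C@H](CC(=O)O)c1c(O)c2c(c(CC=C(C)C)c1OC)O[C@@H](C)[C@H](C)C2 | target

## Totals and risks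

Total step count: 6. Longest linear sequence: 6.

**Step 1.** Risk: a simple phenol may stop at the aryl ester, or give modest ee with a β-alkyl enal. The fallback sets out from 1 and comes back at 5. Pechmann condensation of 1 with ethyl 3-oxohexanoate in MsOH gives 5,7-dimethoxy-4-propylcoumarin F1. A copper hydride catalysed asymmetric conjugate reduction of this flat coumarin (Cu(OAc)2, DTBM-SEGPHOS, PMHS, t-BuOH, toluene) then gives 5. Here C4 is set by hydride delivery instead of by C–C bond formation.

**Step 4.** Risk: the very electron-rich ketone may reduce slowly, and the acid may then erode C9 through the enol or through proton loss from the cation. The fallback sets out from 10 and comes back at 12.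
- Brief methanolysis of the aryl lactone (cat. K2CO3, MeOH, 0 °C) gives the chelated keto phenol methyl (3R)-3-[(2S,3S)-5-hydroxy-7-methoxy-2,3-dimethyl-4-oxochroman-6-yl]hexanoate F2.
- ClCO2Et/Et3N in THF converts its phenol into the aryl ethyl carbonate F3.
- NaBH4 in aqueous THF removes the benzylic oxygen under basic, non-cationic conditions (ketone reduction, carbonate migration and departure, second hydride). This gives methyl (3R)-3-[(2S,3R)-5-hydroxy-7-methoxy-2,3-dimethylchroman-6-yl]hexanoate F4.
- F4 closes to 12 with cat. TsOH in warm toluene.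

**Step 5.** Risk: the cationic prenylation at a position between two alkoxy groups may be slow, and the acid may consume the product alkene. The fallback sets out from 12 and comes back at 14. NBS in MeCN at 0 °C brominates the same single free position to give the 6-bromo lactone F5. A linear-selective Negishi coupling with prenylzinc bromide (Pd(OAc)2/CPhos, THF, rt), which the lactone tolerates, gives 14.

## Further compounds

F1 | step 1 | 5,7-dimethoxy-4-propyl-2H-chromen-2-one | CCCc1cc(=O)oc2cc(OC)cc(OC)c12
F2 | step 4 | methyl (3R)-3-[(2S,3S)-5-hydroxy-7-methoxy-2,3-dimethyl-4-oxochroman-6-yl]hexanoate | CCC[C@H](CC(=O)OC)c1c(O)c2c(cc1OC)O[C@@H](C)[C@H](C)C2=O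
F3 | step 4 | methyl (3R)-3-[(2S,3S)-5-(ethoxycarbonyloxy)-7-methoxy-2,3-dimethyl-4-oxochroman-6-yl]hexanoate | CCC[C@H](CC(=O)OC)c1c(OC(=O)OCC)c2c(cc1OC)O[C@@H](C)[C@H](C)C2=O
F4 | step 4 | methyl (3R)-3-[(2S,3R)-5-hydroxy-7-methoxy-2,3-dimethylchroman-6-yl]hexanoate | CCC[C@H](CC(=O)OC)c1c(O)c2c(cc1OC)O[C@@H](C)[C@H](C)C2
F5 | step 5 | (4R,8S,9R)-6-bromo-5-methoxy-8,9-dimethyl-4-propyl-3,4,9,10-tetrahydro-2H,8H-pyrano[2,3-f]chromen-2-one | CCC[C@H](CC(=O)O1)c2c1c3c(c(Br)c2OC)O[C@@H](C)[C@H](C)C3
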